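**Retrosynthetic overview**

1. Target 14 is a trans-(2S,3S)-2,3-diaryl-1,4-benzodioxane carrying an (E)-3,5-dihydroxystyryl group on C7. Locants used here: O1 sits on the ring A carbon meta to C7, C2 carries the 3,5-dioxygenated ring, C3 carries the catechol ring, then O4. All six phenols travel as benzyl ethers and are freed last.
2. The stilbene bond C7–CH=CH is cut to aryl bromide 11 and 3,5-bis(benzyloxy)styrene 12 (Mizoroki–Heck).
3. The dioxane, the only ring that is made, is opened at O4–C3 to a PMB-masked O4 phenol and a C3 carbinol; these close through the p-benzyloxybenzyl cation, trans from either C3 epimer.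
4. The strategy rests on C2, which is bonded to O1 of ring A, to its own aryl ring and to C3. That is the pattern of a carbene carbon that takes up an O–H and then a carbonyl carbon, so O1–C2 and C2–C3 are made in one three-component step from aryldiazomethane 7, phenol 4 and aldehyde 8; this step fixes C2, the only source of absolute configuration.
5. Ring order: the four benzene rings are bought; the 1,4-dioxane ring is closed in step 6.

Key step: step 5

Remark: 3,5- and 3,4-bis(benzyloxy)benzaldehyde (5 and 8) are taken as purchasable; each is otherwise one benzylation (BnBr, K2CO3, DMF) of the dihydroxybenzaldehyde.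
Remark: the sense of induction of the phosphoric acid in step 5 cannot be predicted with confidence; the enantiomer of TRIP [3,3'-bis(2,4,6-triisopropylphenyl)-1,1'-binaphthyl-2,2'-diyl hydrogen phosphate] that favours (2S) is the one used.

**Route**

Step 1
Reactants: 1 5-bromosalicylaldehyde
Product: 2 5-bromo-2-[(4-methoxybenzyl)oxy]benzaldehyde
Conditions: PMBCl, K2CO3, DMF, 60 °C
Reagents that add atoms: 4-methoxybenzyl chloride, COc1ccc(CCl)cc1
Why: Williamson etherification of the acidic ortho-formyl phenoxide with a reactive benzylic chloride, masking the oxygen that later becomes O4.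

Step 2
Reactants: 2 5-bromo-2-[(4-methoxybenzyl)oxy]benzaldehyde
Product: 4 5-bromo-2-[(4-methoxybenzyl)oxy]phenol, via aryl formate 3 (not isolated)
Conditions: mCPBA, CH2Cl2, 0 °C to rt; aq. NaHCO3/Na2S2O3 wash; then K2CO3 (cat.), MeOH, 0 °C
Reagents that add atoms: 3-chloroperoxybenzoic acid (mCPBA), OOC(=O)c1cccc(Cl)c1
Why: Baeyer–Villiger (Dakin-type) oxidation in which the ortho-alkoxyaryl group migrates in preference to hydride, followed by base-catalysed methanolysis of the formate, which leaves the PMB ether and the bromide untouched and places the free hydroxyl meta to bromine.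

Step 3
Reactants: 5 3,5-bis(benzyloxy)benzaldehyde
Product: 6 (E)-[3,5-bis(benzyloxy)benzylidene]hydrazine
Conditions: N2H4·H2O (10 equiv), EtOH, 0 °C to rt; used crude
Reagents that add atoms: hydrazine (as monohydrate), NN
Why: condensation of an aryl aldehyde with excess hydrazine gives the N-unsubstituted hydrazone, the excess suppressing azine formation.

Step 4
Reactants: 6 (E)-[3,5-bis(benzyloxy)benzylidene]hydrazine
Product: 7 3,5-bis(benzyloxy)phenyldiazomethane
Conditions: activated MnO2, MgSO4, CH2Cl2, 0 °C, dark; cold filtration, solution used at once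
Reagents that add atoms: none
Why: dehydrogenation of an aldehyde hydrazone with MnO2 is an established entry to non-stabilised aryldiazomethanes and delivers a neutral, base-free solution, as the acid co-catalyst of step 5 requires.

Step 5
Reactants: 4 5-bromo-2-[(4-methoxybenzyl)oxy]phenol; 7 3,5-bis(benzyloxy)phenyldiazomethane; 8 3,4-bis(benzyloxy)benzaldehyde
Product: 9 (2S)-1-[3,4-bis(benzyloxy)phenyl]-2-[3,5-bis(benzyloxy)phenyl]-2-{5-bromo-2-[(4-methoxybenzyl)oxy]phenoxy}ethan-1-ol (both carbinol epimers)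
Conditions: Rh2(OAc)4 (2 mol%), TRIP (10 mol%, antipode chosen for the 2S configuration), 4 Å MS, CH2Cl2, −20 °C; 7 (1.5 equiv) added by syringe pump over 4 h to 4 (1.0 equiv) and 8 (1.5 equiv)
Reagents that add atoms: none
Why: Proposed new method: Rh2(OAc)4 takes N2 from 7 (fed slowly, so that carbene dimerisation and protonation of 7 by the phosphoric acid stay minor) and the resulting rhodium benzylidene is attacked by the only free hydroxyl of 4 (O4 is blocked as its PMB ether), giving a rhodium-associated oxonium ylide. The benzylic carbon of this ylide then adds to aldehyde 8, which is hydrogen-bonded to the chiral phosphoric acid while the same acid accepts the acidic oxonium proton, so that O1–C2 and C2–C3 form in one operation before the 1,2-proton shift to the plain benzyl aryl ether occurs. The closest known reaction type is the Rh2(OAc)4/chiral phosphoric acid three-component aldol-type interception of oxonium ylides made from aryldiazoacetates, alcohols and aldehydes; the extension lies in a donor-only aryldiazomethane (no ester to hold the ylide as an enol) and a phenol as the O–H partner. No ring is closed. C2 is set (S) by face selection inside the phosphate-bridged ion pair, whereas the C3 carbinol forms as both epimers, which is harmless because step 6 passes through a planar cation at C3. The step needs C–C trapping to outrun proton transfer and to outrun carbonyl-ylide or epoxide formation with 8; an excess of acid-bound 8, low temperature, molecular sieves and the higher nucleophilicity of the phenol oxygen toward the carbene are relied on for this.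

Step 6
Reactants: 9 (2S)-1-[3,4-bis(benzyloxy)phenyl]-2-[3,5-bis(benzyloxy)phenyl]-2-{5-bromo-2-[(4-methoxybenzyl)oxy]phenoxy}ethan-1-ol
Product: 11 (2S,3S)-3-[3,4-bis(benzyloxy)phenyl]-2-[3,5-bis(benzyloxy)phenyl]-7-bromo-2,3-dihydro-1,4-benzodioxine, via phenol carbinol 10 (not isolated)
Conditions: CF3CO2H (10 equiv), pentamethylbenzene (3 equiv), CH2Cl2, 0 °C
Reagents that add atoms: none
Why: CF3CO2H cleaves the aryl PMB ether (cation taken up by pentamethylbenzene) and ionises the C3 carbinol to a p-benzyloxybenzyl cation that the freed O4 phenol captures in a six-membered SN1 cycloetherification; both C3 epimers give the same planar cation, and the C3 aryl should settle trans to the C2 aryl (the thermodynamic isomer under reversible C3–O4 ionisation), so that C3 becomes (S) under control of the fixed (S)-C2.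

Step 7
Reactants: 5 3,5-bis(benzyloxy)benzaldehyde
Product: 12 3,5-bis(benzyloxy)styrene (1,3-bis(benzyloxy)-5-ethenylbenzene)
Conditions: Ph3PCH3Br, KOtBu, THF, 0 °C to rt
Reagents that add atoms: methyltriphenylphosphonium bromide, C[P+](c1ccccc1)(c1ccccc1)c1ccccc1.[Br-]
Why: Wittig methylenation of a non-enolisable aryl aldehyde with the unstabilised ylide.

Step 8
Reactants: 11 (2S,3S)-3-[3,4-bis(benzyloxy)phenyl]-2-[3,5-bis(benzyloxy)phenyl]-7-bromo-2,3-dihydro-1,4-benzodioxine; 12 3,5-bis(benzyloxy)styrene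
Product: 13 (2S,3S)-3-[3,4-bis(benzyloxy)phenyl]-2-[3,5-bis(benzyloxy)phenyl]-7-[(E)-2-[3,5-bis(benzyloxy)phenyl]ethenyl]-2,3-dihydro-1,4-benzodioxine
Conditions: Pd(OAc)2 (5 mol%), P(o-tol)3 (10 mol%), Et3N, DMF, 100 °C
Reagents that add atoms: none
Why: Mizoroki–Heck arylation of the terminal alkene carbon, in which syn carbopalladation and syn β-hydride elimination should give the (E)-stilbene, while benzyl ethers and the C2/C3 stereocentres are inert to Et3N at this temperature.

Step 9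
Reactants: 13 (2S,3S)-3-[3,4-bis(benzyloxy)phenyl]-2-[3,5-bis(benzyloxy)phenyl]-7-[(E)-2-[3,5-bis(benzyloxy)phenyl]ethenyl]-2,3-dihydro-1,4-benzodioxine
Product: 14 5-[(E)-2-[(2S,3S)-3-(3,4-dihydroxyphenyl)-2-(3,5-dihydroxyphenyl)-2,3-dihydro-1,4-benzodioxin-7-yl]ethenyl]benzene-1,3-diol
Conditions: BCl3 (1 M in CH2Cl2, excess), pentamethylbenzene (excess), CH2Cl2, −78 °C; CHCl3/MeOH quench at −78 °C, then water
Reagents that add atoms: none
Why: Lewis-acid debenzylation in which BCl3 activates each aryl benzyl ether and pentamethylbenzene, a non-basic cation scavenger, captures the benzyl cations irreversibly at −78 °C, conditions under which the (E)-alkene should persist and the two stereocentres are not touched.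

**Compound list**

1 | 5-bromosalicylaldehyde | O=Cc1cc(Br)ccc1O | starting material
2 | 5-bromo-2-[(4-methoxybenzyl)oxy]benzaldehyde | O=Cc1cc(Br)ccc1OCc1ccc(OC)cc1 | intermediate
3 | 5-bromo-2-[(4-methoxybenzyl)oxy]phenyl formate | O=COc1cc(Br)ccc1OCc1ccc(OC)cc1 | intermediate (not isolated)
4 | 5-bromo-2-[(4-methoxybenzyl)oxy]phenol | Oc1cc(Br)ccc1OCc1ccc(OC)cc1 | intermediate
5 | 3,5-bis(benzyloxy)benzaldehyde | O=Cc1cc(OCc2ccccc2)cc(OCc2ccccc2)c1 | starting material
6 | (E)-[3,5-bis(benzyloxy)benzylidene]hydrazine | N/N=C/c1cc(OCc2ccccc2)cc(OCc2ccccc2)c1 | intermediate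
7 | 3,5-bis(benzyloxy)phenyldiazomethane | [N-]=[N+]=Cc1cc(OCc2ccccc2)cc(OCc2ccccc2)c1 | intermediate
8 | 3,4-bis(benzyloxy)benzaldehyde | O=Cc1ccc(OCc2ccccc2)c(OCc2ccccc2)c1 | starting material
9 | (2S)-1-[3,4-bis(benzyloxy)phenyl]-2-[3,5-bis(benzyloxy)phenyl]-2-{5-bromo-2-[(4-methoxybenzyl)oxy]phenoxy}ethan-1-ol, carbinol carbon as both epimers | COc1ccc(COc2ccc(Br)cc2O[C@@H](c2cc(OCc3ccccc3)cc(OCc3ccccc3)c2)C(O)c2ccc(OCc3ccccc3)c(OCc3ccccc3)c2)cc1 | intermediate
10 | (2S)-1-[3,4-bis(benzyloxy)phenyl]-2-[3,5-bis(benzyloxy)phenyl]-2-(5-bromo-2-hydroxyphenoxy)ethan-1-ol, carbinol carbon as both epimers | Oc1ccc(Br)cc1O[C@@H](c1cc(OCc2ccccc2)cc(OCc2ccccc2)c1)C(O)c1ccc(OCc2ccccc2)c(OCc2ccccc2)c1 | intermediate (not isolated)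
11 | (2S,3S)-3-[3,4-bis(benzyloxy)phenyl]-2-[3,5-bis(benzyloxy)phenyl]-7-bromo-2,3-dihydro-1,4-benzodioxine (trans) | Brc1ccc2c(c1)O[C@@H](c1cc(OCc3ccccc3)cc(OCc3ccccc3)c1)[C@H](c1ccc(OCc3ccccc3)c(OCc3ccccc3)c1)O2 | intermediate
12 | 3,5-bis(benzyloxy)styrene | C=Cc1cc(OCc2ccccc2)cc(OCc2ccccc2)c1 | intermediate
13 | (2S,3S)-3-[3,4-bis(benzyloxy)phenyl]-2-[3,5-bis(benzyloxy)phenyl]-7-[(E)-2-[3,5-bis(benzyloxy)phenyl]ethenyl]-2,3-dihydro-1,4-benzodioxine | c1ccccc1COc1cc(OCc2ccccc2)cc(/C=C/c2ccc3c(c2)O[C@@H](c2cc(OCc4ccccc4)cc(OCc4ccccc4)c2)[C@H](c2ccc(OCc4ccccc4)c(OCc4ccccc4)c2)O3)c1 | intermediate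
14 | 5-[(E)-2-[(2S,3S)-3-(3,4-dihydroxyphenyl)-2-(3,5-dihydroxyphenyl)-2,3-dihydro-1,4-benzodioxin-7-yl]ethenyl]benzene-1,3-diol | Oc1cc(O)cc(/C=C/c2ccc3c(c2)O[C@@H](c2cc(O)cc(O)c2)[C@H](c2ccc(O)c(O)c2)O3)c1 | target

**Step count**

Total: 9 steps. Longest linear sequence: 6 steps (1, 2, 5, 6, 8, 9; the branch 3, 4, 5, 6, 8, 9 is equally long).

**Steps most likely to fail**

Step 5 (the step carrying the new method). The oxonium ylide may collapse by proton transfer faster than it adds to the electron-rich, weakly electrophilic aldehyde, so that 4 is merely O-benzylated. In addition, 7 may be consumed by the acid or by carbene dimerisation, and face selection at C2 may be poor. The fallback uses known reactions only, sets out from 7 and 8 (4 enters later) and returns at 9. Diazo compound 7 is allowed to homologate aldehyde 8 in ethanol at 60 °C (addition, loss of N2 and hydride shift) to the deoxybenzoin 1-[3,4-bis(benzyloxy)phenyl]-2-[3,5-bis(benzyloxy)phenyl]ethan-1-one F1. Diazo transfer (4-acetamidobenzenesulfonyl azide, DBU, MeCN) gives 1-[3,4-bis(benzyloxy)phenyl]-2-[3,5-bis(benzyloxy)phenyl]-2-diazoethan-1-one F2. Rh2(OAc)4-catalysed O–H insertion of F2 into phenol 4 gives the racemic, configurationally labile ketone 1-[3,4-bis(benzyloxy)phenyl]-2-[3,5-bis(benzyloxy)phenyl]-2-{5-bromo-2-[(4-methoxybenzyl)oxy]phenoxy}ethan-1-one F3. Asymmetric transfer hydrogenation under dynamic kinetic resolution (RuCl(TsDPEN)(p-cymene), HCO2H/Et3N, with the catalyst enantiomer chosen to deliver 2S) should reduce F3 to one carbinol epimer of 9, which enters step 6 unchanged.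

Step 6. The PMB cation or the C3 cation may be captured intermolecularly by the electron-rich rings. The C3 cation may also lose a proton to an enol ether whose re-protonation would erode C2, or trans selection may be incomplete. The fallback replaces the cationic closure by an SN2 closure, sets out from 9 and returns at 11. Dess–Martin periodinane (NaHCO3, CH2Cl2, 0 °C) converges both epimers to (2S)-1-[3,4-bis(benzyloxy)phenyl]-2-[3,5-bis(benzyloxy)phenyl]-2-{5-bromo-2-[(4-methoxybenzyl)oxy]phenoxy}ethan-1-one F4, which is carried on without chromatography. Chelation-controlled reduction (Zn(BH4)2, Et2O, −30 °C) is expected to favour the anti alcohol (1R,2S)-1-[3,4-bis(benzyloxy)phenyl]-2-[3,5-bis(benzyloxy)phenyl]-2-{5-bromo-2-[(4-methoxybenzyl)oxy]phenoxy}ethan-1-ol F5. Buffered DDQ (CH2Cl2/pH 7 buffer, 0 °C) removes the PMB group to give (1R,2S)-1-[3,4-bis(benzyloxy)phenyl]-2-[3,5-bis(benzyloxy)phenyl]-2-(5-bromo-2-hydroxyphenoxy)ethan-1-ol F6. Mitsunobu etherification (PPh3, DIAD, THF, 0 °C) then closes O4 onto C3 with inversion and gives trans-11.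

Step 9. BCl3 may ionise the C3–O4 bond (a p-oxybenzylic aryl ether) with irreversible capture of the cation by the scavenger. The electron-rich stilbene may be protonated and attacked, and the rings may be C-benzylated while six benzyl cations are released. The fallback uses no Lewis acid and removes the benzyl groups before any alkene is present; it sets out from 11 and returns at 14.
- Miyaura borylation (B2pin2, PdCl2(dppf), KOAc, dioxane, 80 °C) gives (2S,3S)-3-[3,4-bis(benzyloxy)phenyl]-2-[3,5-bis(benzyloxy)phenyl]-7-(4,4,5,5-tetramethyl-1,3,2-dioxaborolan-2-yl)-2,3-dihydro-1,4-benzodioxine F7.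
- Hydrogenolysis (H2, Pd/C, EtOAc/MeOH) gives (2S,3S)-3-(3,4-dihydroxyphenyl)-2-(3,5-dihydroxyphenyl)-7-(4,4,5,5-tetramethyl-1,3,2-dioxaborolan-2-yl)-2,3-dihydro-1,4-benzodioxine F8.
- Silylation (TBSCl, imidazole, DMF) gives the tetrakis(tert-butyldimethylsilyl) ether of F8, (2S,3S)-3-[3,4-bis(tert-butyldimethylsilyloxy)phenyl]-2-[3,5-bis(tert-butyldimethylsilyloxy)phenyl]-7-(4,4,5,5-tetramethyl-1,3,2-dioxaborolan-2-yl)-2,3-dihydro-1,4-benzodioxine F9.
- In parallel, purchasable 3,5-dihydroxybenzaldehyde is silylated to 3,5-bis(tert-butyldimethylsilyloxy)benzaldehyde F10, and Takai olefination (CHI3, CrCl2, THF) converts it into (E)-1,3-bis(tert-butyldimethylsilyloxy)-5-(2-iodoethenyl)benzene F11.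
- Suzuki–Miyaura coupling of F9 with F11 (PdCl2(dppf), K3PO4, DMF, 50 °C) gives the hexasilyl ether (2S,3S)-3-[3,4-bis(tert-butyldimethylsilyloxy)phenyl]-2-[3,5-bis(tert-butyldimethylsilyloxy)phenyl]-7-[(E)-2-[3,5-bis(tert-butyldimethylsilyloxy)phenyl]ethenyl]-2,3-dihydro-1,4-benzodioxine F12.
- Buffered fluoride (tetrabutylammonium fluoride, AcOH, THF, 0 °C) frees 14.

**Further compounds**

F1 | step 5 | 1-[3,4-bis(benzyloxy)phenyl]-2-[3,5-bis(benzyloxy)phenyl]ethan-1-one | O=C(Cc1cc(OCc2ccccc2)cc(OCc2ccccc2)c1)c1ccc(OCc2ccccc2)c(OCc2ccccc2)c1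
F2 | step 5 | 1-[3,4-bis(benzyloxy)phenyl]-2-[3,5-bis(benzyloxy)phenyl]-2-diazoethan-1-one | O=C(C(=[N+]=[N-])c1cc(OCc2ccccc2)cc(OCc2ccccc2)c1)c1ccc(OCc2ccccc2)c(OCc2ccccc2)c1
F3 | step 5 | racemic 1-[3,4-bis(benzyloxy)phenyl]-2-[3,5-bis(benzyloxy)phenyl]-2-{5-bromo-2-[(4-methoxybenzyl)oxy]phenoxy}ethan-1-one | COc1ccc(COc2ccc(Br)cc2OC(c2cc(OCc3ccccc3)cc(OCc3ccccc3)c2)C(=O)c2ccc(OCc3ccccc3)c(OCc3ccccc3)c2)cc1
F4 | step 6 | (2S)-1-[3,4-bis(benzyloxy)phenyl]-2-[3,5-bis(benzyloxy)phenyl]-2-{5-bromo-2-[(4-methoxybenzyl)oxy]phenoxy}ethan-1-one | COc1ccc(COc2ccc(Br)cc2O[C@@H](c2cc(OCc3ccccc3)cc(OCc3ccccc3)c2)C(=O)c2ccc(OCc3ccccc3)c(OCc3ccccc3)c2)cc1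
F5 | step 6 | (1R,2S)-1-[3,4-bis(benzyloxy)phenyl]-2-[3,5-bis(benzyloxy)phenyl]-2-{5-bromo-2-[(4-methoxybenzyl)oxy]phenoxy}ethan-1-ol | COc1ccc(COc2ccc(Br)cc2O[C@@H](c2cc(OCc3ccccc3)cc(OCc3ccccc3)c2)[C@H](O)c2ccc(OCc3ccccc3)c(OCc3ccccc3)c2)cc1
F6 | step 6 | (1R,2S)-1-[3,4-bis(benzyloxy)phenyl]-2-[3,5-bis(benzyloxy)phenyl]-2-(5-bromo-2-hydroxyphenoxy)ethan-1-ol | Oc1ccc(Br)cc1O[C@@H](c1cc(OCc2ccccc2)cc(OCc2ccccc2)c1)[C@H](O)c1ccc(OCc2ccccc2)c(OCc2ccccc2)c1
F7 | step 9 | (2S,3S)-3-[3,4-bis(benzyloxy)phenyl]-2-[3,5-bis(benzyloxy)phenyl]-7-(4,4,5,5-tetramethyl-1,3,2-dioxaborolan-2-yl)-2,3-dihydro-1,4-benzodioxine | CC1(C)OB(OC1(C)C)c1ccc2c(c1)O[C@@H](c1cc(OCc3ccccc3)cc(OCc3ccccc3)c1)[C@H](c1ccc(OCc3ccccc3)c(OCc3ccccc3)c1)O2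
F8 | step 9 | (2S,3S)-3-(3,4-dihydroxyphenyl)-2-(3,5-dihydroxyphenyl)-7-(4,4,5,5-tetramethyl-1,3,2-dioxaborolan-2-yl)-2,3-dihydro-1,4-benzodioxine | CC1(C)OB(OC1(C)C)c1ccc2c(c1)O[C@@H](c1cc(O)cc(O)c1)[C@H](c1ccc(O)c(O)c1)O2
F9 | step 9 | (2S,3S)-3-[3,4-bis(tert-butyldimethylsilyloxy)phenyl]-2-[3,5-bis(tert-butyldimethylsilyloxy)phenyl]-7-(4,4,5,5-tetramethyl-1,3,2-dioxaborolan-2-yl)-2,3-dihydro-1,4-benzodioxine | CC1(C)OB(OC1(C)C)c1ccc2c(c1)O[C@@H](c1cc(O[Si](C)(C)C(C)(C)C)cc(O[Si](C)(C)C(C)(C)C)c1)[C@H](c1ccc(O[Si](C)(C)C(C)(C)C)c(O[Si](C)(C)C(C)(C)C)c1)O2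
F10 | step 9 | 3,5-bis(tert-butyldimethylsilyloxy)benzaldehyde | O=Cc1cc(O[Si](C)(C)C(C)(C)C)cc(O[Si](C)(C)C(C)(C)C)c1
F11 | step 9 | (E)-1,3-bis(tert-butyldimethylsilyloxy)-5-(2-iodoethenyl)benzene | I/C=C/c1cc(O[Si](C)(C)C(C)(C)C)cc(O[Si](C)(C)C(C)(C)C)c1
F12 | step 9 | (2S,3S)-3-[3,4-bis(tert-butyldimethylsilyloxy)phenyl]-2-[3,5-bis(tert-butyldimethylsilyloxy)phenyl]-7-[(E)-2-[3,5-bis(tert-butyldimethylsilyloxy)phenyl]ethenyl]-2,3-dihydro-1,4-benzodioxine | CC(C)(C)[Si](C)(C)Oc1cc(O[Si](C)(C)C(C)(C)C)cc(/C=C/c2ccc3c(c2)O[C@@H](c2cc(O[Si](C)(C)C(C)(C)C)cc(O[Si](C)(C)C(C)(C)C)c2)[C@H](c2ccc(O[Si](C)(C)C(C)(C)C)c(O[Si](C)(C)C(C)(C)C)c2)O3)c1
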